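**Retrosynthetic overview**

- Ring carbons: C1 (methacrylate carbinol), C2, C3 (isobutyrate carbinol), C4 (quaternary, methyl), C5, C6 (ketone), C7, C8 (alkene carbon with methyl), C9, C10, C11 (CMe2). The plan rests on the cyclobutane C4–C5–C10–C9, whose diagonals are spanned by the enone bridge C6–C7–C8 and the saturated bridge C3–C2–C1–C11. Its fifteen skeletal carbons are three isoprene units joined head to tail (C10–C9–C8(Me)–C7, C6–C5–C4(Me)–C3, C2–C1–C11(Me)2), so C10–C11, C5–C10 and C4–C9 are the bonds a folded farnesyl chain makes by cation–alkene addition.
- Late stage: the methacrylate at O1 (put on last) and the isobutyrate at O3 are removed, the C1 and C3 oxygens go back to enzymatic C–H hydroxylations and the C6 carbonyl to an allylic oxidation. This leads to the hydrocarbon α-longipinene.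
- Key disconnection: α-longipinene to (2E,6E)-farnesyl diphosphate by a class 1 sesquiterpene synthase. Forward ring order: eleven-membered ring (C10–C11), then its transannular division into the six-membered ring C5–C6–C7–C8–C9–C10 and the seven-membered ring (C5–C10), then the cyclobutane (C4–C9).
- Farnesyl diphosphate comes from (2E,6E)-farnesol by allylic chlorination and displacement with hydrogen diphosphate.

Key step: step 3

**Remarks**

- Assumption: a recombinant α-longipinene synthase that folds the chain in the sense giving hydrocarbon 8 is taken as available. The enantiomer is to be confirmed (chiral GC, optical rotation against an authentic sample) before 8 is carried on. The required cage, (1R,2S,7R,8R) in tricyclo[5.4.0.0(2,8)]undec-9-ene numbering, is the configuration assigned to (+)-α-longipinene of conifer oleoresin, so a plant-type enzyme is the first choice.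
- Cage compounds are named with the overview numbering, not the customary longipinane numbering. The change of the C4 and C10 descriptors between 8 and 10 is a priority effect of the new carbonyl; no centre is inverted.
- In the non-isolated intermediates 7 and 9 one centre carries no descriptor: C3 of nerolidyl diphosphate is fixed by the enzyme and not assigned here, and C6 of the peroxide forms as either epimer and is destroyed in the same step.

**Route**

Step 1
Reactants: 1 (2E,6E)-farnesol
Product: 3 (2E,6E)-farnesyl chloride, via farnesyloxydimethylsulfonium chloride 2 (not isolated)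
Conditions: NCS, Me2S, CH2Cl2, −40 °C to 0 °C
Reagents that add atoms: N-chlorosuccinimide, O=C1CCC(=O)N1Cl
Why: Corey–Kim chlorination, in which chloride displaces the alkoxysulfonium group of 2 at the primary allylic carbon under non-acidic conditions, so that neither allylic transposition nor loss of the 2E geometry is expected; no stereocentre is formed.

Step 2
Reactants: 3 (2E,6E)-farnesyl chloride; 4 tris(tetrabutylammonium) hydrogen diphosphate
Product: 6 trisammonium (2E,6E)-farnesyl diphosphate, via bis(tetrabutylammonium) farnesyl hydrogen diphosphate 5 (not isolated)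
Conditions: 4 (2 equiv), MeCN, rt; then Dowex 50WX8 (NH4+ form), aq. NH4HCO3/i-PrOH; lyophilisation, cellulose chromatography
Reagents that add atoms: tris(tetrabutylammonium) hydrogen diphosphate (4), CCCC[N+](CCCC)(CCCC)CCCC.CCCC[N+](CCCC)(CCCC)CCCC.CCCC[N+](CCCC)(CCCC)CCCC.OP(=O)([O-])OP(=O)([O-])[O-]; ammonium hydrogen carbonate, [NH4+].OC(=O)[O-]
Why: SN2 displacement of a primary allylic chloride by the hydrogen diphosphate anion in a dipolar aprotic solvent followed by cation exchange, the standard preparation of allylic diphosphates; no stereocentre is formed.

Step 3
Reactants: 6 trisammonium (2E,6E)-farnesyl diphosphate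
Product: 8 (4S,5R,9R,10R)-α-longipinene, via enzyme-bound nerolidyl diphosphate 7 (not isolated)
Conditions: α-longipinene synthase (recombinant, purified), MgCl2, HEPES pH 7.5, DTT, glycerol, pentane overlay, 30 °C; AgNO3-impregnated SiO2 to remove co-products
Reagents that add atoms: none
Why: Class 1 terpene synthase cationic polycyclisation, the reaction by which longipinene- and longifolene-type hydrocarbons are known to arise from farnesyl diphosphate: the magnesium-bound diphosphate ionises from C10, recombines at C8 to give enzyme-bound nerolidyl diphosphate 7, and after rotation about C8–C9 re-ionises to the cisoid allyl cation. The C1=C11 alkene adds to C10 through C11 (endo closure of the eleven-membered ring, cation at C1), a 1,3-hydride shift from C10 to C1 regenerates the allyl cation C10–C9–C8, and the C4=C5 alkene adds through C5 to C10 across the macrocycle, which closes the six-membered ring C5–C6–C7–C8–C9–C10 in the exo mode and the seven-membered ring C1–C2–C3–C4–C5–C10–C11 in the endo mode and leaves a tertiary cation at C4. The now Z-configured C8=C9 alkene captures C4 through C9 (exo closure of the cyclobutane C4–C5–C10–C9, tertiary cation at C8) and a proton is removed from C7, plausibly by the bound diphosphate. The relative configuration of C4, C5, C9 and C10 is fixed by the cage, since the two diagonals of the cyclobutane can only be bridged on opposite faces, and the absolute sense is set by the fold that the chiral active site imposes on the chain. The selectivities needed are capture of the C4 cation by C9 instead of C8 (longibornyl manifold) or early proton loss, and final proton loss from C7 instead of the C8 methyl; the natural substrate secures none of this beyond the proximity created by the Z alkene, so it rests on the product specificity of the chosen enzyme, which holds the C4 cation folded over C9 and shields it from water.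

Step 4
Reactants: 8 (4S,5R,9R,10R)-α-longipinene
Product: 10 (4R,5R,9R,10S)-longipin-7-en-6-one, via 6-(tert-butylperoxy)-α-longipinene 9 (not isolated)
Conditions: Rh2(cap)4 (dirhodium tetrakis(caprolactamate), 1 mol %), t-BuOOH (70% aq., 5 equiv), K2CO3, CH2Cl2, rt
Reagents that add atoms: tert-butyl hydroperoxide, CC(C)(C)OO
Why: Radical allylic oxidation with tert-butyl hydroperoxide under dirhodium caprolactamate catalysis (the pinene-to-verbenone pattern): the tert-butylperoxyl radical abstracts hydrogen from the ring methylene C6, the allyl radical is trapped as peroxide 9 and this collapses to the enone, while the bridgehead allylic C9–H is not abstracted because its radical cannot overlap with the alkene; no stereocentre is formed.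

Step 5
Reactants: 10 (4R,5R,9R,10S)-longipin-7-en-6-one
Product: 11 (3R,4R,5R,9R,10S)-3-hydroxylongipin-7-en-6-one (hydroxyl on the face of the seven-membered ring that looks toward C5)
Conditions: cytochrome P450 BM3 (CYP102A1) variant selected for C3 (purified), NADP+ (cat.), phosphite dehydrogenase, Na2HPO3, catalase, air, K2HPO4/KH2PO4 buffer pH 8.0, 2% DMSO, 25 °C
Reagents that add atoms: dioxygen, O=O
Why: Cytochrome P450 C–H hydroxylation (hydrogen abstraction by the iron-oxo haem and oxygen rebound with retention), a reaction that engineered BM3 variants perform on unactivated methylene groups next to quaternary carbons of terpenoid ketones; the variant, chosen by screening an active-site library against 10, presents the C3 hydrogen on the C5 face to the oxidant, which sets 3R, while the electron-poor enone alkene and the C–H bonds near the carbonyl are deactivated.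

Step 6
Reactants: 11 (3R,4R,5R,9R,10S)-3-hydroxylongipin-7-en-6-one; 12 isobutyric anhydride
Product: 13 (3R,4R,5R,9R,10S)-3-(isobutyryloxy)longipin-7-en-6-one
Conditions: (i-PrCO)2O, DMAP, Et3N, CH2Cl2, rt
Reagents that add atoms: isobutyric anhydride (12), CC(C)C(=O)OC(=O)C(C)C
Why: DMAP-catalysed acylation (nucleophilic catalysis through the acylpyridinium ion) of the only hydroxyl group; the C3–O bond is not broken, so 3R is retained.

Step 7
Reactants: 13 (3R,4R,5R,9R,10S)-3-(isobutyryloxy)longipin-7-en-6-one
Product: 14 (1R,3R,4R,5R,9R,10S)-1-hydroxy-3-(isobutyryloxy)longipin-7-en-6-one (hydroxyl on the face toward C9, trans to O3)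
Conditions: second cytochrome P450 BM3 (CYP102A1) variant selected for C1 (purified), NADP+ (cat.), phosphite dehydrogenase, Na2HPO3, catalase, air, K2HPO4/KH2PO4 buffer pH 8.0, 2% DMSO, 25 °C
Reagents that add atoms: dioxygen, O=O
Why: Second cytochrome P450 hydroxylation by the same radical rebound mechanism, using a variant screened against ester 13 for the C1 hydrogen on the C9 face, which sets 1R with retention; purified enzyme is used so that no esterase of a cell extract cleaves the isobutyrate.

Step 8
Reactants: 14 (1R,3R,4R,5R,9R,10S)-1-hydroxy-3-(isobutyryloxy)longipin-7-en-6-one; 15 methacrylic anhydride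
Product: 16 (1R,3R,4R,5R,9R,10S)-3-(isobutyryloxy)-1-(methacryloyloxy)longipin-7-en-6-one (CNP0214356.1)
Conditions: methacrylic anhydride, DMAP, Et3N, BHT (cat.), CH2Cl2, 0 °C to rt
Reagents that add atoms: methacrylic anhydride (15), C=C(C)C(=O)OC(=O)C(C)=C
Why: DMAP-catalysed acylation of the remaining neopentylic hydroxyl with the anhydride, BHT suppressing radical polymerisation of the methacrylate; the C1–O bond is untouched, so 1R is retained and the product is the target.

**Compound list**

1 | (2E,6E)-farnesol | CC(C)=CCC/C(C)=C/CC/C(C)=C/CO | starting material
2 | farnesyloxydimethylsulfonium chloride | CC(C)=CCC/C(C)=C/CC/C(C)=C/CO[S+](C)C.[Cl-] | intermediate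
3 | (2E,6E)-farnesyl chloride | CC(C)=CCC/C(C)=C/CC/C(C)=C/CCl | intermediate
4 | tris(tetrabutylammonium) hydrogen diphosphate | CCCC[N+](CCCC)(CCCC)CCCC.CCCC[N+](CCCC)(CCCC)CCCC.CCCC[N+](CCCC)(CCCC)CCCC.OP(=O)([O-])OP(=O)([O-])[O-] | starting material
5 | bis(tetrabutylammonium) (2E,6E)-farnesyl hydrogen diphosphate | CC(C)=CCC/C(C)=C/CC/C(C)=C/COP(=O)([O-])OP(=O)(O)[O-].CCCC[N+](CCCC)(CCCC)CCCC.CCCC[N+](CCCC)(CCCC)CCCC | intermediate
6 | trisammonium (2E,6E)-farnesyl diphosphate | CC(C)=CCC/C(C)=C/CC/C(C)=C/COP(=O)([O-])OP(=O)([O-])[O-].[NH4+].[NH4+].[NH4+] | intermediate
7 | (6E)-nerolidyl diphosphate, enzyme-bound, C3 configuration set by the enzyme and not assigned | CC(C)=CCC/C(C)=C/CCC(C)(C=C)OP(=O)([O-])OP(=O)([O-])[O-].[NH4+].[NH4+].[NH4+] | intermediate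
8 | (4S,5R,9R,10R)-α-longipinene | C1CC[C@@]2(C)[C@@H]3CC=C(C)[C@H]2[C@@H]3C1(C)C | intermediate
9 | 6-(tert-butylperoxy)-α-longipinene, either C6 epimer | C1CC[C@@]2(C)[C@@H]3C(OOC(C)(C)C)C=C(C)[C@H]2[C@@H]3C1(C)C | intermediate
10 | (4R,5R,9R,10S)-longipin-7-en-6-one | C1CC[C@@]2(C)[C@@H]3C(=O)C=C(C)[C@H]2[C@@H]3C1(C)C | intermediate
11 | (3R,4R,5R,9R,10S)-3-hydroxylongipin-7-en-6-one | C1C[C@@H](O)[C@@]2(C)[C@@H]3C(=O)C=C(C)[C@H]2[C@@H]3C1(C)C | intermediate
12 | isobutyric anhydride | CC(C)C(=O)OC(=O)C(C)C | starting material
13 | (3R,4R,5R,9R,10S)-3-(isobutyryloxy)longipin-7-en-6-one | C1C[C@@H](OC(=O)C(C)C)[C@@]2(C)[C@@H]3C(=O)C=C(C)[C@H]2[C@@H]3C1(C)C | intermediate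
14 | (1R,3R,4R,5R,9R,10S)-1-hydroxy-3-(isobutyryloxy)longipin-7-en-6-one | O[C@@H]1C[C@@H](OC(=O)C(C)C)[C@@]2(C)[C@@H]3C(=O)C=C(C)[C@H]2[C@@H]3C1(C)C | intermediate
15 | methacrylic anhydride | C=C(C)C(=O)OC(=O)C(C)=C | starting material
16 | (1R,3R,4R,5R,9R,10S)-3-(isobutyryloxy)-1-(methacryloyloxy)longipin-7-en-6-one, CNP0214356.1 | C=C(C)C(=O)O[C@@H]1C[C@@H](OC(=O)C(C)C)[C@@]2(C)[C@@H]3C(=O)C=C(C)[C@H]2[C@@H]3C1(C)C | target

**Step count**

Total step count: 8. Longest linear sequence: 8 steps, from 1 to 16.

**Steps most likely to fail**

Step 5 (hydroxylation of C3). The oxidant may be steered to the more open C2 methylene, to the allylic C8 methyl group or to the wrong face of C3, so that regio- or facial control is lost. The fallback sets out from 10 and comes back at 11, and no longer asks the C–H oxidation for the configuration. Any hydroxylase variant, or a fungal whole-cell biotransformation, that oxidises C3 from the other face would give (3S,4R,5R,9R,10S)-3-hydroxylongipin-7-en-6-one F1, alone or mixed with 11. Dess–Martin oxidation would converge this material on (4R,5R,9R,10S)-longipin-7-ene-3,6-dione F2. The saturated C3 carbonyl would then be reduced with a ketoreductase picked from a panel for hydride delivery to the C9 face (NADPH, i-PrOH), the conjugated and less electrophilic C6 carbonyl being left, to give 11. NaBH4 in MeOH/CH2Cl2 at −78 °C is the chemical alternative for the chemoselectivity; its facial outcome would have to be determined.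

Step 7 (hydroxylation of C1 in ester 13). Oxidation may be diverted to the tertiary C–H of the isobutyryl group or to C2, the lipophilic ester may bind unproductively, or the ester may be lost by hydrolysis. The fallback sets out from 11 and comes back at 14, with acylation and oxidation in the opposite order. The free alcohol 11, which offers the enzyme a hydrogen-bond donor as a second anchor, would be hydroxylated at C1 by a variant screened against it to give (1R,3R,4R,5R,9R,10S)-1,3-dihydroxylongipin-7-en-6-one F3. The two hydroxyls would then be told apart by acylation with isobutyric anhydride 12 (1 equiv), DMAP (cat.), 2,4,6-collidine, CH2Cl2, −40 °C, or with Candida antarctica lipase B and vinyl isobutyrate. The expectation, to be verified, is that O3 (neighbour C4, whose substituents are tied back in rings) reacts ahead of O1 (neighbour C11 with two free methyl groups), giving 14.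

Step 3 (cyclisation). The C4 cation may be diverted before the cyclobutane closes (C4–C8 bonding into the longibornyl manifold or early proton loss), the last proton may be taken from the C8 methyl group instead of C7, or the chosen enzyme may fold the chain in the mirror-image sense. Slow turnover through diphosphate inhibition and hydrolysis of 6 adds to this. The fallback sets out from 6 and comes back at 8, and no longer asks the enzyme for the position of the alkene. A synthase that runs the same three closures but ends by deprotonating the methyl group would give β-longipinene F4, together with whatever 8 it forms. Treatment of the hydrocarbon mixture with KNH(CH2)3NH2 (from KH and H2N(CH2)3NH2) in H2N(CH2)3NH2 at rt, the base known to move the exocyclic alkene of β-pinene into the ring, would equilibrate F4 to the trisubstituted endocyclic isomer 8. Co-products of other skeletons would be removed on AgNO3-impregnated SiO2. An enzyme of the wrong absolute fold can only be answered by another enzyme, which is why the enantiomer check is placed directly after step 3.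

**Further compounds**

F1 | step 5 | (3S,4R,5R,9R,10S)-3-hydroxylongipin-7-en-6-one | C1C[C@H](O)[C@@]2(C)[C@@H]3C(=O)C=C(C)[C@H]2[C@@H]3C1(C)C
F2 | step 5 | (4R,5R,9R,10S)-longipin-7-ene-3,6-dione | C1CC(=O)[C@@]2(C)[C@@H]3C(=O)C=C(C)[C@H]2[C@@H]3C1(C)C
F3 | step 7 | (1R,3R,4R,5R,9R,10S)-1,3-dihydroxylongipin-7-en-6-one | O[C@@H]1C[C@@H](O)[C@@]2(C)[C@@H]3C(=O)C=C(C)[C@H]2[C@@H]3C1(C)C
F4 | step 3 | β-longipinene, exocyclic C8 methylene isomer of 8 with the same cage configuration | C1CC[C@@]2(C)[C@@H]3CCC(=C)[C@H]2[C@@H]3C1(C)C
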